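**Retrosynthetic overview**

1. Locants follow the daucane skeleton: C1 (quaternary fusion carbon, C15 methyl), C2–C3–C4 (ring A, five-membered; C4 carries the isopropyl group), C5 (fusion CH), C6–C7–C8 (C14 methyl)–C9–C10 (ring B, seven-membered); β is the face of the C15 methyl.
2. The tiglates are put on one at a time (C6 first, C10 last), so that the free 10α-hydroxyl alone directs the 8α,9α-epoxidation. The 6β-oxygen with the 5β-hydrogen (hydroboration of C5=C6) and the C14 methyl (reduced ester) come from one intermediate, a dauca-5,8-dien-14-oate.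
3. That cyclohepta-1,4-diene is cut at C7–C8 and C10–C1: rhodium-carbenoid cyclopropanation of a ring A vinylcyclopentene (C1, C5, C6, C7) by an (E)-4-alkoxyvinyldiazoacetate (C8, C9, C10), then divinylcyclopropane rearrangement, a formal (4+3) cycloaddition.
4. Enabling feature: in ring B the oxygen functions sit on C6, on C8/C9 (epoxide) and on C10 around the C7 methylene, so ring B is a masked cyclohepta-1,4-diene (C5=C6 and C8=C9 flanking C7, with C10 and quaternary C1 as the adjacent sp3 pair), the retron of a cis-divinylcyclopropane spanning C6–C7–C8.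
5. Order of ring formation: ring A first, from (S)-terpinen-4-ol by allylic oxidation, directed reduction, ozonolysis and aldol ring contraction; ring B second, in the key step.

Key step: step 9

Remark: (S)-(+)-terpinen-4-ol and 2-[(4-methoxybenzyl)oxy]acetaldehyde are taken as purchasable, the former in high enantiomeric purity, which then fixes the enantiomeric purity of ring A.

**Route**

Step 1
Reactants: 1 (S)-terpinen-4-ol
Product: 3 (R)-5-hydroxy-2-methyl-5-(propan-2-yl)cyclohex-2-en-1-one, via allylic diol 2 (not isolated)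
Conditions: SeO2 (0.3 equiv), t-BuOOH, CH2Cl2, 0 to 23 °C; then MnO2, CH2Cl2, 23 °C
Reagents that add atoms: tert-butyl hydroperoxide, CC(C)(C)OO (terminal oxidant; the oxygen atom is relayed through selenium dioxide, O=[Se]=O)
Why: Riley allylic oxidation (ene reaction, then 2,3-sigmatropic shift) should hydroxylate the ring CH2 attached to the methyl-bearing alkene carbon, the other ring allylic CH2 being neopentyl, and MnO2 then converges the epimeric allylic alcohols and any enone already formed on enone 3 without touching the tertiary carbinol stereocentre.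

Step 2
Reactants: 3 (R)-5-hydroxy-2-methyl-5-(propan-2-yl)cyclohex-2-en-1-one
Product: 4 (1S,5R)-2-methyl-5-(propan-2-yl)cyclohex-2-ene-1,5-diol
Conditions: Me4NBH(OAc)3, MeCN/AcOH (1:1), −30 °C
Reagents that add atoms: none
Why: Evans–Saksena hydroxyl-directed reduction: the tertiary hydroxyl (axial, since the isopropyl group is equatorial) binds the triacetoxyborohydride and delivers hydride to the ketone on its own face, so the new secondary hydroxyl should come out trans to it (1,3-anti), with 1,2-reduction of the enone.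

Step 3
Reactants: 4 (1S,5R)-2-methyl-5-(propan-2-yl)cyclohex-2-ene-1,5-diol
Product: 5 (1S,5R)-2-methyl-5-(propan-2-yl)-1,5-bis(triethylsilyloxy)cyclohex-2-ene
Conditions: Et3SiOTf (2.6 equiv), 2,6-lutidine, CH2Cl2, −78 to 0 °C
Reagents that add atoms: triethylsilyl trifluoromethanesulfonate, CC[Si](CC)(CC)OS(=O)(=O)C(F)(F)F
Why: Silyl triflate silylation protects the hindered tertiary and the allylic secondary hydroxyl in one operation ahead of the ozonolysis, enamine and carbenoid steps.

Step 4
Reactants: 5 (1S,5R)-2-methyl-5-(propan-2-yl)-1,5-bis(triethylsilyloxy)cyclohex-2-ene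
Product: 6 (3S,5S)-6-oxo-3-(propan-2-yl)-3,5-bis(triethylsilyloxy)heptanal
Conditions: O3, CH2Cl2, −78 °C; then PPh3, −78 to 23 °C
Reagents that add atoms: ozone, [O-][O+]=O
Why: Ozonolysis with reductive work-up cleaves the only C=C bond to the methyl ketone and the aldehyde; the silyl ethers and both stereocentres are unaffected.

Step 5
Reactants: 6 (3S,5S)-6-oxo-3-(propan-2-yl)-3,5-bis(triethylsilyloxy)heptanal
Product: 8 (3S,5R)-2-methyl-5-(propan-2-yl)-3,5-bis(triethylsilyloxy)cyclopent-1-ene-1-carbaldehyde, via aldol adduct 7 (not isolated)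
Conditions: piperidine (0.2 equiv), AcOH (0.2 equiv), PhMe, 4 Å molecular sieves, 23 to 50 °C
Reagents that add atoms: none
Why: Amine-catalysed intramolecular aldol condensation: the enamine of the aldehyde attacks the methyl ketone in a 5-exo-trig closure and dehydration gives the tetrasubstituted enal, the mild buffered conditions being chosen to limit β-elimination of the silyloxy group and epimerisation next to the ketone.

Step 6
Reactants: 8 (3S,5R)-2-methyl-5-(propan-2-yl)-3,5-bis(triethylsilyloxy)cyclopent-1-ene-1-carbaldehyde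
Product: 9 (3S,5R)-1-ethenyl-2-methyl-5-(propan-2-yl)-3,5-bis(triethylsilyloxy)cyclopent-1-ene
Conditions: Ph3PCH3Br, KOt-Bu, THF, 0 to 23 °C
Reagents that add atoms: methyltriphenylphosphonium bromide, C[P+](c1ccccc1)(c1ccccc1)c1ccccc1.[Br-]
Why: Wittig methylenation of the hindered but non-enolisable enal should give the 1,3-diene without affecting the stereocentres.

Step 7
Reactants: 10 ethyl diazoacetate, 11 2-[(4-methoxybenzyl)oxy]acetaldehyde
Product: 12 ethyl 2-diazo-3-hydroxy-4-[(4-methoxybenzyl)oxy]butanoate (racemic)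
Conditions: DBU (0.1 equiv), MeCN, 0 to 23 °C
Reagents that add atoms: none
Why: Base-catalysed aldol-type addition of the diazoacetate carbanion to the aldehyde carbonyl, a standard entry to β-hydroxy-α-diazo esters.

Step 8
Reactants: 12 ethyl 2-diazo-3-hydroxy-4-[(4-methoxybenzyl)oxy]butanoate
Product: 13 ethyl (3E)-2-diazo-4-[(4-methoxybenzyl)oxy]but-3-enoate
Conditions: POCl3, Et3N, CH2Cl2, 0 °C
Reagents that add atoms: none
Why: Dehydration of the β-hydroxy-α-diazo ester through its dichlorophosphate gives the vinyldiazoacetate, the conjugated enol ether being expected as the more stable E isomer needed for the stereochemical course of step 9.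

Step 9
Reactants: 9 (3S,5R)-1-ethenyl-2-methyl-5-(propan-2-yl)-3,5-bis(triethylsilyloxy)cyclopent-1-ene, 13 ethyl (3E)-2-diazo-4-[(4-methoxybenzyl)oxy]but-3-enoate
Product: 15 ethyl 10α-[(4-methoxybenzyl)oxy]-2β,4α-bis(triethylsilyloxy)dauca-5,8-dien-14-oate, via cis-divinylcyclopropane 14 (not isolated)
Conditions: Rh2(R-DOSP)4 (1 mol %), hexanes, −40 to 23 °C, slow addition of 13 (1.5 equiv); then PhMe, 90 °C
Reagents that add atoms: none
Why: The dirhodium carbenoid from 13 cyclopropanates the monosubstituted vinyl group of 9 (future C6=C7) with the usual donor/acceptor preference for the cyclopropane whose cyclopentenyl and alkoxyvinyl groups are cis (14), and on warming this cis-divinylcyclopropane undergoes the 3,3-sigmatropic (Cope) rearrangement, so that the C7–C8 bond comes from the cyclopropanation and the C10–C1 bond from the rearrangement while the transient C6–C8 bond is broken; the closest known reaction type is the rhodium-catalysed tandem cyclopropanation/Cope rearrangement (formal (4+3) cycloaddition) of vinyldiazoacetates with 1,3-dienes, including cases that create a quaternary carbon. Ring B closes in the sigmatropic step through a boat transition state, the only geometry in which the two vinyl termini of a cis-divinylcyclopropane can reach each other. The boat fixes the relative configuration of the two new stereocentres: the E-alkoxy group on C10 and the ring A carbon C2 on C1 are both exo and end up cis, so the C10 oxygen is trans to the C15 methyl (10α, 1β-methyl). Which face of the ring A double bond C1 uses is decided at the cyclopropanation stage by the chiral catalyst; Rh2(R-DOSP)4 is expected, from its established sense of induction with vinyldiazoacetates, to be the enantiomer that places the new bond on the α face, anti to the C2 silyloxy group, and this is the matched case because the alternative boat would press that silyloxy group against the incoming C10 terminus. The step needs site selectivity (terminal vinyl over the tetrasubstituted ring alkene and over insertion into the allylic C–H bond at C2), which the strong preference of donor/acceptor carbenoids for monosubstituted alkenes should secure, and reaction at the carbenoid carbon and not at the vinylogous terminus, which the hydrocarbon solvent, the electron-rich carboxylate catalyst and the E-substituted terminus should secure. Heating is required because the C15 methyl points into the boat.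

Step 10
Reactants: 15 ethyl 10α-[(4-methoxybenzyl)oxy]-2β,4α-bis(triethylsilyloxy)dauca-5,8-dien-14-oate
Product: 17 ethyl 6β-hydroxy-10α-[(4-methoxybenzyl)oxy]-2β,4α-bis(triethylsilyloxy)-5β-dauc-8-en-14-oate, via C6 alkylborane 16 (not isolated)
Conditions: BH3·THF, THF, 0 to 23 °C; then NaBO3·4H2O, THF/H2O, 23 °C
Reagents that add atoms: sodium perborate, [Na+].[Na+].O[B-]1(O)OO[B-](O)(O)OO1
Why: Hydroboration–oxidation: borane should add to the electron-rich trisubstituted C5=C6 bond in preference to the deactivated enoate, boron at the less substituted C6 and hydrogen at C5, syn and from the β face because ring B is folded under the α face (C10 and the C4 silyloxy group lie there), and oxidation with retention sets 6β-OH and 5β-H.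

Step 11
Reactants: 17 ethyl 6β-hydroxy-10α-[(4-methoxybenzyl)oxy]-2β,4α-bis(triethylsilyloxy)-5β-dauc-8-en-14-oate
Product: 18 10α-[(4-methoxybenzyl)oxy]-2β,4α-bis(triethylsilyloxy)-5β-dauc-8-ene-6β,14-diol
Conditions: i-Bu2AlH, CH2Cl2, −78 °C; aqueous potassium sodium tartrate work-up
Reagents that add atoms: none
Why: DIBAL reduction of the conjugated ester should stop cleanly at the primary allylic alcohol at low temperature; ethers and silyl ethers are inert.

Step 12
Reactants: 18 10α-[(4-methoxybenzyl)oxy]-2β,4α-bis(triethylsilyloxy)-5β-dauc-8-ene-6β,14-diol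
Product: 20 10α-[(4-methoxybenzyl)oxy]-2β,4α-bis(triethylsilyloxy)-5β-dauc-8-en-6β-ol, via allylic mesylate 19 (not isolated)
Conditions: MsCl (1.05 equiv), Et3N, CH2Cl2, −40 °C; then LiBHEt3, THF, −40 to 0 °C
Reagents that add atoms: none
Why: The primary allylic hydroxyl is sulfonylated much faster than the hindered secondary 6β-hydroxyl, and direct SN2 displacement of the allylic mesylate by triethylborohydride should convert CH2OMs into the C14 methyl without moving the C8=C9 double bond.

Step 13
Reactants: 20 10α-[(4-methoxybenzyl)oxy]-2β,4α-bis(triethylsilyloxy)-5β-dauc-8-en-6β-ol, 21 tiglic acid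
Product: 22 10α-[(4-methoxybenzyl)oxy]-2β,4α-bis(triethylsilyloxy)-5β-dauc-8-en-6β-yl (E)-2-methylbut-2-enoate
Conditions: 21 (1.5 equiv), 2,4,6-Cl3C6H2COCl, Et3N, THF, 23 °C; then 20, DMAP, PhMe, 40 °C
Reagents that add atoms: none
Why: Yamaguchi esterification of the only free hydroxyl (6β) through the mixed anhydride and DMAP installs the first tiglate without isomerising its E double bond, while the 10α-oxygen stays masked as the 4-methoxybenzyl ether and the silyl ethers are untouched.

Step 14
Reactants: 22 10α-[(4-methoxybenzyl)oxy]-2β,4α-bis(triethylsilyloxy)-5β-dauc-8-en-6β-yl (E)-2-methylbut-2-enoate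
Product: 23 10α-hydroxy-2β,4α-bis(triethylsilyloxy)-5β-dauc-8-en-6β-yl (E)-2-methylbut-2-enoate
Conditions: DDQ, CH2Cl2/pH 7 phosphate buffer, 0 °C
Reagents that add atoms: none
Why: Oxidative cleavage of the 4-methoxybenzyl ether by DDQ (hydride abstraction, hydrolysis of the oxocarbenium ion) frees the allylic 10α-hydroxyl under neutral conditions that leave the silyl ethers, the tiglate and the ring alkene intact.

Step 15
Reactants: 23 10α-hydroxy-2β,4α-bis(triethylsilyloxy)-5β-dauc-8-en-6β-yl (E)-2-methylbut-2-enoate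
Product: 24 8α,9α-epoxy-10α-hydroxy-2β,4α-bis(triethylsilyloxy)-5β-daucan-6β-yl (E)-2-methylbut-2-enoate
Conditions: VO(acac)2 (5 mol %), t-BuOOH (decane), CH2Cl2, 0 to 23 °C
Reagents that add atoms: tert-butyl hydroperoxide, CC(C)(C)OO
Why: Vanadium-catalysed hydroxyl-directed epoxidation: the allylic 10α-hydroxyl, now the only free hydroxyl, binds the vanadium peroxide and delivers oxygen to C8=C9 on its own face (cis epoxy alcohols are the rule for cyclohept-2-enols), which sets the 8α,9α-epoxide with the C14 methyl β, and the electron-poor tiglate double bond is not attacked.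

Step 16
Reactants: 24 8α,9α-epoxy-10α-hydroxy-2β,4α-bis(triethylsilyloxy)-5β-daucan-6β-yl (E)-2-methylbut-2-enoate, 21 tiglic acid
Product: 25 8α,9α-epoxy-2β,4α-bis(triethylsilyloxy)-5β-daucane-6β,10α-diyl bis[(E)-2-methylbut-2-enoate]
Conditions: 21 (3 equiv), 2,4,6-Cl3C6H2COCl, Et3N, THF, 23 °C; then 24, DMAP, PhMe, 60 °C
Reagents that add atoms: none
Why: A second Yamaguchi esterification acylates the remaining, neopentyl 10α-hydroxyl with the strongly activated acylpyridinium species under conditions that neither open the epoxide nor isomerise either tiglate, both silyl ethers staying in place.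

Step 17
Reactants: 25 8α,9α-epoxy-2β,4α-bis(triethylsilyloxy)-5β-daucane-6β,10α-diyl bis[(E)-2-methylbut-2-enoate]
Product: 26 8α,9α-epoxy-2β,4α-dihydroxy-5β-daucane-6β,10α-diyl bis[(E)-2-methylbut-2-enoate] (CNP0265715.1)
Conditions: HF·pyridine, pyridine, THF, 0 to 23 °C
Reagents that add atoms: none
Why: Fluoride-mediated cleavage of the two triethylsilyl ethers under buffered conditions should release the 2β- and 4α-hydroxyls without opening the epoxide or cleaving or migrating the tiglates.

**Compound list**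

1 | (S)-terpinen-4-ol, (1S)-4-methyl-1-(propan-2-yl)cyclohex-3-en-1-ol | CC1=CC[C@](O)(C(C)C)CC1 | starting material
2 | (5R)-2-methyl-5-(propan-2-yl)cyclohex-2-ene-1,5-diol, both C1 epimers | CC1=CC[C@](O)(C(C)C)CC1O | intermediate
3 | (R)-5-hydroxy-2-methyl-5-(propan-2-yl)cyclohex-2-en-1-one | CC1=CC[C@](O)(C(C)C)CC1=O | intermediate
4 | (1S,5R)-2-methyl-5-(propan-2-yl)cyclohex-2-ene-1,5-diol (hydroxyls trans) | CC1=CC[C@](O)(C(C)C)C[C@@H]1O | intermediate
5 | (1S,5R)-2-methyl-5-(propan-2-yl)-1,5-bis(triethylsilyloxy)cyclohex-2-ene | CC1=CC[C@](O[Si](CC)(CC)CC)(C(C)C)C[C@@H]1O[Si](CC)(CC)CC | intermediate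
6 | (3S,5S)-6-oxo-3-(propan-2-yl)-3,5-bis(triethylsilyloxy)heptanal | O=CC[C@](O[Si](CC)(CC)CC)(C(C)C)C[C@H](O[Si](CC)(CC)CC)C(C)=O | intermediate
7 | (3S,5R)-2-hydroxy-2-methyl-5-(propan-2-yl)-3,5-bis(triethylsilyloxy)cyclopentane-1-carbaldehyde, C1 and C2 undefined | O=CC1C(C)(O)[C@@H](O[Si](CC)(CC)CC)C[C@@]1(O[Si](CC)(CC)CC)C(C)C | intermediate
8 | (3S,5R)-2-methyl-5-(propan-2-yl)-3,5-bis(triethylsilyloxy)cyclopent-1-ene-1-carbaldehyde (silyloxy groups trans) | O=CC1=C(C)[C@@H](O[Si](CC)(CC)CC)C[C@@]1(O[Si](CC)(CC)CC)C(C)C | intermediate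
9 | (3S,5R)-1-ethenyl-2-methyl-5-(propan-2-yl)-3,5-bis(triethylsilyloxy)cyclopent-1-ene | C=CC1=C(C)[C@@H](O[Si](CC)(CC)CC)C[C@@]1(O[Si](CC)(CC)CC)C(C)C | intermediate
10 | ethyl diazoacetate | CCOC(=O)C=[N+]=[N-] | starting material
11 | 2-[(4-methoxybenzyl)oxy]acetaldehyde | O=CCOCc1ccc(OC)cc1 | starting material
12 | ethyl 2-diazo-3-hydroxy-4-[(4-methoxybenzyl)oxy]butanoate (racemic) | CCOC(=O)C(=[N+]=[N-])C(O)COCc1ccc(OC)cc1 | intermediate
13 | ethyl (3E)-2-diazo-4-[(4-methoxybenzyl)oxy]but-3-enoate | CCOC(=O)C(=[N+]=[N-])/C=C/OCc1ccc(OC)cc1 | intermediate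
14 | ethyl (1S,2R)-1-{(E)-2-[(4-methoxybenzyl)oxy]ethenyl}-2-[(3S,5R)-2-methyl-5-(propan-2-yl)-3,5-bis(triethylsilyloxy)cyclopent-1-en-1-yl]cyclopropane-1-carboxylate (alkoxyvinyl and cyclopentenyl cis) | CCOC(=O)[C@@]1(/C=C/OCc2ccc(OC)cc2)C[C@@H]1C3=C(C)[C@@H](O[Si](CC)(CC)CC)C[C@@]3(O[Si](CC)(CC)CC)C(C)C | intermediate
15 | ethyl 10α-[(4-methoxybenzyl)oxy]-2β,4α-bis(triethylsilyloxy)dauca-5,8-dien-14-oate | CCOC(=O)C1=C[C@H](OCc2ccc(OC)cc2)[C@@]3(C)C(=CC1)[C@](O[Si](CC)(CC)CC)(C(C)C)C[C@@H]3O[Si](CC)(CC)CC | intermediate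
16 | 6β-boranyl derivative of 17 (BH2 in place of the 6β-OH, 5β-H) | B[C@H]1CC(C(=O)OCC)=C[C@H](OCc3ccc(OC)cc3)[C@@]2(C)[C@@H]1[C@](O[Si](CC)(CC)CC)(C(C)C)C[C@@H]2O[Si](CC)(CC)CC | intermediate
17 | ethyl 6β-hydroxy-10α-[(4-methoxybenzyl)oxy]-2β,4α-bis(triethylsilyloxy)-5β-dauc-8-en-14-oate | O[C@H]1CC(C(=O)OCC)=C[C@H](OCc3ccc(OC)cc3)[C@@]2(C)[C@@H]1[C@](O[Si](CC)(CC)CC)(C(C)C)C[C@@H]2O[Si](CC)(CC)CC | intermediate
18 | 10α-[(4-methoxybenzyl)oxy]-2β,4α-bis(triethylsilyloxy)-5β-dauc-8-ene-6β,14-diol | O[C@H]1CC(CO)=C[C@H](OCc3ccc(OC)cc3)[C@@]2(C)[C@@H]1[C@](O[Si](CC)(CC)CC)(C(C)C)C[C@@H]2O[Si](CC)(CC)CC | intermediate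
19 | 14-methanesulfonate of 18 | O[C@H]1CC(COS(C)(=O)=O)=C[C@H](OCc3ccc(OC)cc3)[C@@]2(C)[C@@H]1[C@](O[Si](CC)(CC)CC)(C(C)C)C[C@@H]2O[Si](CC)(CC)CC | intermediate
20 | 10α-[(4-methoxybenzyl)oxy]-2β,4α-bis(triethylsilyloxy)-5β-dauc-8-en-6β-ol | O[C@H]1CC(C)=C[C@H](OCc3ccc(OC)cc3)[C@@]2(C)[C@@H]1[C@](O[Si](CC)(CC)CC)(C(C)C)C[C@@H]2O[Si](CC)(CC)CC | intermediate
21 | tiglic acid, (E)-2-methylbut-2-enoic acid | C/C=C(\C)C(=O)O | starting material
22 | 10α-[(4-methoxybenzyl)oxy]-2β,4α-bis(triethylsilyloxy)-5β-dauc-8-en-6β-yl (E)-2-methylbut-2-enoate | C/C=C(\C)C(=O)O[C@H]1CC(C)=C[C@H](OCc3ccc(OC)cc3)[C@@]2(C)[C@@H]1[C@](O[Si](CC)(CC)CC)(C(C)C)C[C@@H]2O[Si](CC)(CC)CC | intermediate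
23 | 10α-hydroxy-2β,4α-bis(triethylsilyloxy)-5β-dauc-8-en-6β-yl (E)-2-methylbut-2-enoate | C/C=C(\C)C(=O)O[C@H]1CC(C)=C[C@H](O)[C@@]2(C)[C@@H]1[C@](O[Si](CC)(CC)CC)(C(C)C)C[C@@H]2O[Si](CC)(CC)CC | intermediate
24 | 8α,9α-epoxy-10α-hydroxy-2β,4α-bis(triethylsilyloxy)-5β-daucan-6β-yl (E)-2-methylbut-2-enoate | C/C=C(\C)C(=O)O[C@H]1C[C@]2(C)O[C@@H]2[C@H](O)[C@@]2(C)[C@@H]1[C@](O[Si](CC)(CC)CC)(C(C)C)C[C@@H]2O[Si](CC)(CC)CC | intermediate
25 | 8α,9α-epoxy-2β,4α-bis(triethylsilyloxy)-5β-daucane-6β,10α-diyl bis[(E)-2-methylbut-2-enoate] | C/C=C(\C)C(=O)O[C@H]1C[C@]2(C)O[C@@H]2[C@H](OC(=O)/C(C)=C/C)[C@@]2(C)[C@@H]1[C@](O[Si](CC)(CC)CC)(C(C)C)C[C@@H]2O[Si](CC)(CC)CC | intermediate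
26 | 8α,9α-epoxy-2β,4α-dihydroxy-5β-daucane-6β,10α-diyl bis[(E)-2-methylbut-2-enoate] (4β-isopropyl, 1β- and 8β-methyl) | C/C=C(\C)C(=O)O[C@H]1C[C@]2(C)O[C@@H]2[C@H](OC(=O)/C(C)=C/C)[C@@]2(C)[C@@H]1[C@](O)(C(C)C)C[C@@H]2O | target

**Step count**

Total steps: 17. Longest linear sequence: 15 steps (steps 1–6 and 9–17; steps 7 and 8 form the second fragment).

**Steps most likely to fail**

Step 9. The alkoxy-substituted carbenoid may react at its vinylogous terminus, or the diazo compound may cyclise before it reaches the catalyst. The encumbered cis-divinylcyclopropane may also divert by ring opening in place of the rearrangement. The fallback sets out from 9 and returns at 15, and moves the C10 oxygenation to after the ring formation. The parent reagent ethyl 2-diazobut-3-enoate F1 (from ethyl but-3-enoate, 4-acetamidobenzenesulfonyl azide and DBU) is used under the same catalyst in hexanes and then heated. It should give, through the cis-divinylcyclopropane F2, the diene ester ethyl 2β,4α-bis(triethylsilyloxy)dauca-5,8-dien-14-oate F3. SeO2 in dioxane at 80 °C should then oxidise the γ-position of the enoate (ene reaction at the α-carbon C8 with loss of hydrogen from C10) to the epimeric 10-hydroxy esters F4. MnO2 converges these on the 10-oxo ester F5. Luche reduction (NaBH4, CeCl3·7H2O, MeOH, −78 °C), with hydride arriving on the exposed β face, should give the 10α-hydroxy ester F6. 4-Methoxybenzyl trichloroacetimidate with catalytic La(OTf)3 then returns to 15.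

Step 10. Hydroboration of the doubly neopentyl C5=C6 bond may be slow enough for borane to attack the enoate, or boron may be delivered from the wrong face. The fallback sets out from 15 and returns at 17, and replaces hydroboration by epoxidation and radical epoxide opening. Buffered m-CPBA (NaHCO3, CH2Cl2, 0 °C) should epoxidise only the electron-rich C5=C6 bond, from the exposed β face, to the 5β,6β-epoxy ester F7. The trivalent titanium reagent Cp2TiCl (from Cp2TiCl2 and Zn) with 1,4-cyclohexadiene in THF should then open the epoxide homolytically at the tertiary C5–O bond. The 6β-oxygen is retained, and the C5 radical takes hydrogen on the exposed β face to give 17.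

Step 1. The allylic oxidation may show poor site selectivity between the ring CH2 and the C7 methyl; the homoallylic tertiary alcohol may close to a cyclic ether under the acidic conditions, or the hydroxy enone may dehydrate and aromatise. The fallback sets out from 1 and returns at 8, and introduces the ring A oxygen after the ring contraction. Silylation (Et3SiOTf, 2,6-lutidine) gives the silyl ether of (S)-terpinen-4-ol F8, and ozonolysis (O3; PPh3) then gives (3S)-6-oxo-3-(propan-2-yl)-3-(triethylsilyloxy)heptanal F9. Piperidine/AcOH should give, through the aldol adduct F10, (5R)-2-methyl-5-(propan-2-yl)-5-(triethylsilyloxy)cyclopent-1-ene-1-carbaldehyde F11. Et3SiOTf/Et3N converts the enal into the ring-conjugated dienol silyl ether F12. Dimethyldioxirane in acetone at −40 °C (vinylogous Rubottom oxidation) should attack the ring double bond on the face away from the C5 silyloxy group and give the γ-hydroxy enal (3S,5R)-3-hydroxy-2-methyl-5-(propan-2-yl)-5-(triethylsilyloxy)cyclopent-1-ene-1-carbaldehyde F13; any C3 epimer would be removed by chromatography. Et3SiCl/imidazole then gives 8.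

**Further compounds**

F1 | step 9 | ethyl 2-diazobut-3-enoate | C=CC(=[N+]=[N-])C(=O)OCC
F2 | step 9 | ethyl 1-ethenyl-2-[(3S,5R)-2-methyl-5-(propan-2-yl)-3,5-bis(triethylsilyloxy)cyclopent-1-en-1-yl]cyclopropane-1-carboxylate (vinyl and cyclopentenyl cis, same sense as 14) | CCOC(=O)[C@@]1(C=C)C[C@@H]1C3=C(C)[C@@H](O[Si](CC)(CC)CC)C[C@@]3(O[Si](CC)(CC)CC)C(C)C
F3 | step 9 | ethyl 2β,4α-bis(triethylsilyloxy)dauca-5,8-dien-14-oate | CCOC(=O)C1=CC[C@@]3(C)C(=CC1)[C@](O[Si](CC)(CC)CC)(C(C)C)C[C@@H]3O[Si](CC)(CC)CC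
F4 | step 9 | ethyl 10-hydroxy-2β,4α-bis(triethylsilyloxy)dauca-5,8-dien-14-oate, both C10 epimers | CCOC(=O)C1=CC(O)[C@@]3(C)C(=CC1)[C@](O[Si](CC)(CC)CC)(C(C)C)C[C@@H]3O[Si](CC)(CC)CC
F5 | step 9 | ethyl 10-oxo-2β,4α-bis(triethylsilyloxy)dauca-5,8-dien-14-oate | CCOC(=O)C1=CC(=O)[C@@]3(C)C(=CC1)[C@](O[Si](CC)(CC)CC)(C(C)C)C[C@@H]3O[Si](CC)(CC)CC
F6 | step 9 | ethyl 10α-hydroxy-2β,4α-bis(triethylsilyloxy)dauca-5,8-dien-14-oate | CCOC(=O)C1=C[C@H](O)[C@@]3(C)C(=CC1)[C@](O[Si](CC)(CC)CC)(C(C)C)C[C@@H]3O[Si](CC)(CC)CC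
F7 | step 10 | ethyl 5β,6β-epoxy-10α-[(4-methoxybenzyl)oxy]-2β,4α-bis(triethylsilyloxy)dauc-8-en-14-oate | CCOC(=O)C1=C[C@H](OCc2ccc(OC)cc2)[C@@]3(C)[C@]4(O[C@H]4C1)[C@](O[Si](CC)(CC)CC)(C(C)C)C[C@@H]3O[Si](CC)(CC)CC
F8 | step 1 | triethyl{[(1S)-4-methyl-1-(propan-2-yl)cyclohex-3-en-1-yl]oxy}silane | CC1=CC[C@](O[Si](CC)(CC)CC)(C(C)C)CC1
F9 | step 1 | (3S)-6-oxo-3-(propan-2-yl)-3-(triethylsilyloxy)heptanal | O=CC[C@](O[Si](CC)(CC)CC)(C(C)C)CCC(C)=O
F10 | step 1 | (5R)-2-hydroxy-2-methyl-5-(propan-2-yl)-5-(triethylsilyloxy)cyclopentane-1-carbaldehyde, C1 and C2 undefined | O=CC1C(C)(O)CC[C@@]1(O[Si](CC)(CC)CC)C(C)C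
F11 | step 1 | (5R)-2-methyl-5-(propan-2-yl)-5-(triethylsilyloxy)cyclopent-1-ene-1-carbaldehyde | O=CC1=C(C)CC[C@@]1(O[Si](CC)(CC)CC)C(C)C
F12 | step 1 | triethylsilyl dienol ether of F11 (ring C2=C3 and exocyclic C1=CH–OSiEt3 double bonds) | CC1=CC[C@@](O[Si](CC)(CC)CC)(C(C)C)C1=CO[Si](CC)(CC)CC
F13 | step 1 | (3S,5R)-3-hydroxy-2-methyl-5-(propan-2-yl)-5-(triethylsilyloxy)cyclopent-1-ene-1-carbaldehyde | O=CC1=C(C)[C@@H](O)C[C@@]1(O[Si](CC)(CC)CC)C(C)C
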